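**Retrosynthetic overview**

- Numbering: chain carbons run from C1′ (carbinol carbon on ring B, the 4-substituted 2,6-dihydroxyphenyl ether ring) to C14′ (benzylic CH2 on ring A, the resorcinol ring). The macrocycle is 22-membered: C1′–C14′, three atoms of ring A, the ether O, four atoms of ring B.
- Key disconnection C5′–C6′: a decarboxylative radical cascade on seco acid 16. A cyclopropane (C6′, C7′, C8′) on C9′ opens to the C8′=C9′ alkene, and the C6′ radical closes the macrocycle on C5′ of a vinyl sulfone. The enabling feature is the pair of CH2 groups C6′ and C7′ between the new bond and the alkene (C6′–C7′–C8′=C9′ is the open form of a cyclopropylcarbinyl unit), together with the purely methylene C4′, which can carry a traceless PhSO2 group; the diaryl ether between rings A and B holds the chain ends within reach.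
- Seco acid 16: ether O–ring A bond by Chan–Lam coupling, C14′–ring A by B-alkyl Suzuki coupling, C2′–C3′ by enolate SN2′ allylation.
- Ring order: rings A and B are bought; the only ring made is the macrocycle (step 9). C1′ (R) is then set by CBS reduction, followed by desulfonylation and MOM removal.

Key step: step 9

Remark: C9′ (compounds 10–16) and C4′ (compounds 17, 18) are stereocentres of no consequence, since C9′ becomes an alkene carbon and C4′ becomes CH2; these compounds are carried as racemates or epimer mixtures.

**Route**

Step 1
Reactants: 1 acetosyringone (1-(4-hydroxy-3,5-dimethoxyphenyl)ethanone); 2 (3-bromo-5-methoxyphenyl)boronic acid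
Product: 3 1-[4-(3-bromo-5-methoxyphenoxy)-3,5-dimethoxyphenyl]ethanone
Conditions: 2 (2 equiv), Cu(OAc)2 (1 equiv), pyridine (5 equiv), 4 Å molecular sieves, CH2Cl2, dry air, 25 °C
Reagents that add atoms: none
Why: Chan–Lam oxidative O-arylation, in which the copper phenoxide of 1 transmetalates with 2 and C–O reductive elimination from a trivalent copper intermediate should form the hindered diaryl ether at room temperature (air returns copper to the divalent state) without touching the aryl bromide.

Step 2
Reactants: 3
Product: 4 1-[4-(3-bromo-5-hydroxyphenoxy)-3,5-dihydroxyphenyl]ethanone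
Conditions: BBr3 (6 equiv), CH2Cl2, −78 → 25 °C; then MeOH, H2O
Reagents that add atoms: none
Why: Lewis-acid cleavage of aryl methyl ethers (complexation, then SN2 attack of bromide on methyl) should free all three phenols, while the diaryl ether, aryl bromide and ketone are inert to BBr3.

Step 3
Reactants: 4
Product: 5 1-{4-[3-bromo-5-(methoxymethoxy)phenoxy]-3,5-bis(methoxymethoxy)phenyl}ethanone
Conditions: MOMCl (4.5 equiv), K2CO3 (6 equiv), acetone, 0 → 25 °C
Reagents that add atoms: chloromethyl methyl ether, COCCl
Why: Williamson-type O-alkylation of the three phenoxides installs acetal protection that is stable to bases, fluoride, radicals and reductants and is removed at the end by mild acid.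

Step 4
Reactants: 6 cyclopropylacetic acid
Product: 7 2-(trimethylsilyl)ethyl cyclopropylacetate
Conditions: 2-(trimethylsilyl)ethanol (1.2 equiv), DCC, DMAP (0.1 equiv), CH2Cl2, 0 → 25 °C
Reagents that add atoms: 2-(trimethylsilyl)ethanol, C[Si](C)(C)CCO
Why: Steglich esterification gives an ester that tolerates enolate, borane and palladium chemistry and is later cleaved by fluoride without hydroxide.

Step 5
Reactants: 7; 8 5-bromopent-1-ene
Product: 10 2-(trimethylsilyl)ethyl 2-cyclopropylhept-6-enoate (racemic), via lithium ester enolate 9 (not isolated)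
Conditions: LDA (1.1 equiv), THF, −78 °C; then 8 (1.3 equiv), DMPU, −78 → 25 °C
Reagents that add atoms: none
Why: SN2 alkylation of the lithium ester enolate by a primary bromide joins C9′ to C10′; the cyclopropane is stable next to the enolate, and the new α-centre is racemic, which does not matter because it ends as an alkene carbon.

Step 6
Reactants: 10; 5
Product: 12 2-(trimethylsilyl)ethyl 7-{3-[4-acetyl-2,6-bis(methoxymethoxy)phenoxy]-5-(methoxymethoxy)phenyl}-2-cyclopropylheptanoate (racemic), via alkylborane 11 (not isolated)
Conditions: 10 (1.3 equiv), 9-BBN (1.3 equiv), THF, 0 → 25 °C; then 5, Pd(dppf)Cl2 (5 mol%), K3PO4 (3 M aq), DMF, 60 °C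
Reagents that add atoms: none
Why: anti-Markovnikov hydroboration of the terminal alkene followed by B-alkyl Suzuki–Miyaura coupling with the aryl bromide forms the C14′–ring A bond, and ketone, ester, acetals and cyclopropane are tolerated.

Step 7
Reactants: 12
Product: 13 7-{3-[4-acetyl-2,6-bis(methoxymethoxy)phenoxy]-5-(methoxymethoxy)phenyl}-2-cyclopropylheptanoic acid (racemic)
Conditions: TBAF (3 equiv), THF, 25 °C; then 0.5 M HCl, 0 °C
Reagents that add atoms: none
Why: fluoride attacks silicon and the ester fragments by β-elimination to ethene, Me3SiF and the carboxylate, which frees the acid without hydroxide and before any Michael acceptor is present.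

Step 8
Reactants: 13; 14 2,3-bis(phenylsulfonyl)prop-1-ene
Product: 16 7-{3-[2,6-bis(methoxymethoxy)-4-(4-(phenylsulfonyl)pent-4-enoyl)phenoxy]-5-(methoxymethoxy)phenyl}-2-cyclopropylheptanoic acid (racemic), via dilithium carboxylate–enolate dianion 15 (not isolated)
Conditions: LiHMDS (2.2 equiv), THF, −78 °C; then 14 (1.05 equiv), −78 → −40 °C; then dilute HCl to pH 4
Reagents that add atoms: none
Why: two equivalents of LiHMDS give the carboxylate/methyl-ketone enolate dianion (the α-branched carboxylate is not deprotonated further), and the enolate carbon adds to the terminal CH2 of 14 with loss of benzenesulfinate (SN2′ addition–elimination), which installs the 2-(phenylsulfonyl)allyl unit C3′–C5′.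

Step 9
Reactants: 16
Product: 17 macrocyclic keto sulfone: the 22-membered C1′ ketone of the target's tris(methoxymethyl) ether bearing PhSO2 at C4′ (racemic at C4′), C8′=C9′ E
Conditions: [Ir(dF(CF3)ppy)2(dtbbpy)]PF6 (2 mol%), K2HPO4 (1.2 equiv), degassed DMSO (1 mM), 450 nm LEDs, 20 °C
Reagents that add atoms: none
Why: Proposed new method: the excited iridium photocatalyst oxidises the carboxylate of 16 and loss of CO2 gives the secondary cyclopropylcarbinyl radical at C9′, which opens by strain-releasing β-scission (far faster than any bimolecular trapping) to the primary homoallyl radical at C6′ with the C8′=C9′ double bond; this nucleophilic radical adds to the unsubstituted terminus C5′ of the vinyl sulfone, and the α-sulfonyl radical at C4′ is reduced by the reduced photocatalyst and protonated, so the cycle is redox-neutral and needs no hydride donor. The closest known reaction types are the photoredox decarboxylative Giese addition (also used to close peptide macrocycles onto acrylamides), the ring opening of cyclopropylcarbinyl radicals used as radical clocks, and the endo radical macrocyclisation of ω-haloalkyl acrylates; joining them into one ring-opening/macrocyclisation cascade is the new element. The only ring closed is the 22-membered macrocycle, by 22-endo-trig attack at C5′ (attack at the substituted C4′ is disfavoured sterically and by polarity). No lasting stereocentre is made: the racemic C9′ centre of 16 is destroyed on decarboxylation and the C4′ centre forms as a racemate that step 11 erases, while the alkene geometry is controlled in the ring opening, where the bisected transition state keeps the C10′ chain anti to the breaking ring bond and so should favour E. The step needs ring opening before trapping (secured by the unimolecular rate of the opening), E over Z (secured by that conformational preference and by the E preference of the equilibrating homoallyl radicals, with any minor Z isomer to be removed on AgNO3-impregnated silica), and cyclisation over oligomerisation or reduction (secured by 1 mM dilution, the polarity match of a primary alkyl radical with a 1,1-disubstituted vinyl sulfone, and the absence of a good hydrogen-atom donor).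

Step 10
Reactants: 17
Product: 18 (1′R)-carbinol: tris(methoxymethyl) ether of the target bearing PhSO2 at C4′ (both C4′ epimers), C8′=C9′ E
Conditions: (S)-2-methyl-CBS-oxazaborolidine (0.3 equiv), catecholborane (2 equiv), toluene, −78 → −40 °C; then MeOH, aq NaOH wash
Reagents that add atoms: none
Why: Corey–Bakshi–Shibata reduction, in which the (S)-oxazaborolidine binds the ketone with ring B as the large and the C2′ methylene as the small substituent and directs hydride from catecholborane to the Si face, should set C1′ as R, while catecholborane at low temperature leaves the isolated alkene and the sulfone untouched.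

Step 11
Reactants: 18
Product: 19 tris(methoxymethyl) ether of the target (C1′ R, C8′=C9′ E)
Conditions: Na/Hg (6% Na, 8 equiv), Na2HPO4, MeOH/THF (3:1), −20 → 0 °C
Reagents that add atoms: none
Why: reductive desulfonylation by single-electron transfer from sodium amalgam cleaves the C4′–S bond and buffered methanol protonates the carbanion, which erases the C4′ centre, while the isolated E-alkene, acetals, diaryl ether and benzylic alcohol are not reduced under these conditions.

Step 12
Reactants: 19
Product: 20 target
Conditions: HCl (0.5 M in MeOH), 25 → 40 °C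
Reagents that add atoms: none
Why: acid-catalysed acetal exchange with methanol removes the three aryl MOM groups, and the benzylic carbinol (its cation only weakly stabilised by one para-aryloxy and two meta-oxygen groups) and the isolated alkene should survive dilute acid, so C1′ stays R.

**Compound list**

1 | acetosyringone, 1-(4-hydroxy-3,5-dimethoxyphenyl)ethanone | CC(=O)c1cc(OC)c(O)c(OC)c1 | starting material
2 | (3-bromo-5-methoxyphenyl)boronic acid | COc1cc(Br)cc(c1)B(O)O | starting material
3 | 1-[4-(3-bromo-5-methoxyphenoxy)-3,5-dimethoxyphenyl]ethanone | CC(=O)c1cc(OC)c(Oc2cc(Br)cc(OC)c2)c(OC)c1 | intermediate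
4 | 1-[4-(3-bromo-5-hydroxyphenoxy)-3,5-dihydroxyphenyl]ethanone | CC(=O)c1cc(O)c(Oc2cc(Br)cc(O)c2)c(O)c1 | intermediate
5 | 1-{4-[3-bromo-5-(methoxymethoxy)phenoxy]-3,5-bis(methoxymethoxy)phenyl}ethanone | CC(=O)c1cc(OCOC)c(Oc2cc(Br)cc(OCOC)c2)c(OCOC)c1 | intermediate
6 | cyclopropylacetic acid | OC(=O)CC1CC1 | starting material
7 | 2-(trimethylsilyl)ethyl cyclopropylacetate | C[Si](C)(C)CCOC(=O)CC1CC1 | intermediate
8 | 5-bromopent-1-ene | BrCCCC=C | starting material
9 | lithium enolate of ester 7 | C[Si](C)(C)CCOC([O-])=CC1CC1.[Li+] | intermediate (not isolated)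
10 | 2-(trimethylsilyl)ethyl 2-cyclopropylhept-6-enoate (racemic) | C[Si](C)(C)CCOC(=O)C(CCCC=C)C1CC1 | intermediate
11 | 2-(trimethylsilyl)ethyl 7-(9-borabicyclo[3.3.1]nonan-9-yl)-2-cyclopropylheptanoate | C[Si](C)(C)CCOC(=O)C(CCCCCB1C2CCCC1CCC2)C1CC1 | intermediate (not isolated)
12 | 2-(trimethylsilyl)ethyl 7-{3-[4-acetyl-2,6-bis(methoxymethoxy)phenoxy]-5-(methoxymethoxy)phenyl}-2-cyclopropylheptanoate (racemic) | C[Si](C)(C)CCOC(=O)C(CCCCCc1cc(OCOC)cc(Oc2c(OCOC)cc(cc2OCOC)C(C)=O)c1)C1CC1 | intermediate
13 | 7-{3-[4-acetyl-2,6-bis(methoxymethoxy)phenoxy]-5-(methoxymethoxy)phenyl}-2-cyclopropylheptanoic acid (racemic) | OC(=O)C(CCCCCc1cc(OCOC)cc(Oc2c(OCOC)cc(cc2OCOC)C(C)=O)c1)C1CC1 | intermediate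
14 | 2,3-bis(phenylsulfonyl)prop-1-ene | C=C(CS(=O)(=O)c1ccccc1)S(=O)(=O)c1ccccc1 | starting material
15 | dilithium carboxylate–enolate dianion of 13 | [Li+].[Li+].[O-]C(=O)C(CCCCCc1cc(OCOC)cc(Oc2c(OCOC)cc(cc2OCOC)C(=C)[O-])c1)C1CC1 | intermediate (not isolated)
16 | 7-{3-[2,6-bis(methoxymethoxy)-4-(4-(phenylsulfonyl)pent-4-enoyl)phenoxy]-5-(methoxymethoxy)phenyl}-2-cyclopropylheptanoic acid (racemic) | OC(=O)C(CCCCCc1cc(OCOC)cc(Oc2c(OCOC)cc(cc2OCOC)C(=O)CCC(=C)S(=O)(=O)c3ccccc3)c1)C1CC1 | intermediate
17 | macrocyclic keto sulfone (C1′ ketone, PhSO2 at C4′, racemic at C4′, C8′=C9′ E, three MOM ethers) | COCOc1cc2cc(c1)Oc1c(OCOC)cc(cc1OCOC)C(=O)CCC(CCC/C=C/CCCCC2)S(=O)(=O)c1ccccc1 | intermediate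
18 | macrocyclic (1′R)-hydroxy sulfone (PhSO2 at C4′, both C4′ epimers, C8′=C9′ E, three MOM ethers) | COCOc1cc2cc(c1)Oc1c(OCOC)cc(cc1OCOC)[C@H](O)CCC(CCC/C=C/CCCCC2)S(=O)(=O)c1ccccc1 | intermediate
19 | tris(methoxymethyl) ether of the target (C1′ R, C8′=C9′ E) | COCOc1cc2cc(c1)Oc1c(OCOC)cc(cc1OCOC)[C@H](O)CCCCCC/C=C/CCCCC2 | intermediate
20 | target | Oc1cc2cc(c1)Oc1c(O)cc(cc1O)[C@H](O)CCCCCC/C=C/CCCCC2 | target

**Step count and risks**

Total steps: 12. Longest linear sequence: 10 (steps 1, 2, 3, 6, 7, 8, 9, 10, 11, 12); steps 4 and 5 form the side branch that joins at step 6.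

Steps most likely to fail:

1. Step 9 (the step that carries the proposed-new-method label). The ring opening may not be E-selective enough. The E and Z homoallyl radicals can also interconvert by reversible reclosure to the cyclopropylcarbinyl radical while they wait for the slow macrocyclisation. Intermolecular addition (oligomerisation) or hydrogen-atom capture from the solvent may outrun ring closure. The fallback uses known chemistry and fixes the alkene geometry before ring closure by an ionic rearrangement; it sets out from 5 and comes back at 17. Hex-5-enal and cyclopropylmagnesium bromide (both bought) give 1-cyclopropylhex-5-en-1-ol F1. The cationic Julia olefin synthesis (48% HBr, ZnBr2, 0 °C) should turn it into (6E)-9-bromonona-1,6-diene F2. 9-BBN adds only to the terminal alkene, giving the alkylborane F3 (not isolated), which is coupled with 5 under the step 6 conditions to give the bromo ketone F4. LiHMDS (1.05 equiv, THF, −78 °C) gives its lithium enolate F5 (not isolated), which is allylated with 14 to the bromo vinyl sulfone ketone F6. A conventional radical macrocyclisation of the primary bromide onto the vinyl sulfone ((Me3Si)3SiH by slow addition, Et3B/air, toluene, −20 °C, 1 mM) then gives 17. The low temperature is chosen so that addition to the vinyl sulfone outruns reclosure of the homoallyl radical.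

2. Step 1. C–O bond formation at the doubly ortho-substituted, electron-poor phenol may be slow, so that protodeboronation, oxidation or homocoupling of the boronic acid consumes 2 first. The fallback sets out from 1 and comes back at 3. An Ullmann-type coupling of 1 with bought 1,3-dibromo-5-methoxybenzene (3 equiv; CuI, picolinic acid, K3PO4, DMSO, 90 °C) gives 3 directly; the excess dibromide limits double arylation. It makes no new compound (F0).

3. Step 8. Proton transfer from the acidic allylic CH2 of 14 to the enolate, double allylation, or oxa-Michael ring closure of the product enolate onto the new vinyl sulfone may compete with the single SN2′ event. The fallback sets out from 13 and comes back at 16. The same dianion 15 is alkylated with 2,3-dibromoprop-1-ene (no acidic protons, no Michael acceptor) to the 2-bromoallyl keto acid F7. Palladium-catalysed C–S coupling with thiophenol (Pd2(dba)3, Xantphos, iPr2NEt, dioxane, 90 °C) gives the vinyl sulfide keto acid F8. Oxidation at sulfur with mCPBA (2.1 equiv, CH2Cl2, 0 °C) gives 16.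

Further compounds

F1 | step 9 | 1-cyclopropylhex-5-en-1-ol | OC(CCCC=C)C1CC1
F2 | step 9 | (6E)-9-bromonona-1,6-diene | C=CCCC/C=C/CCBr
F3 | step 9 | 9-[(6E)-9-bromonon-6-en-1-yl]-9-borabicyclo[3.3.1]nonane (not isolated) | BrCC/C=C/CCCCCB1C2CCCC1CCC2
F4 | step 9 | 1-{4-[3-((6E)-9-bromonon-6-en-1-yl)-5-(methoxymethoxy)phenoxy]-3,5-bis(methoxymethoxy)phenyl}ethanone | CC(=O)c1cc(OCOC)c(Oc2cc(CCCCC/C=C/CCBr)cc(OCOC)c2)c(OCOC)c1
F5 | step 9 | lithium enolate of F4 (not isolated) | [Li+].[O-]C(=C)c1cc(OCOC)c(Oc2cc(CCCCC/C=C/CCBr)cc(OCOC)c2)c(OCOC)c1
F6 | step 9 | 1-{4-[3-((6E)-9-bromonon-6-en-1-yl)-5-(methoxymethoxy)phenoxy]-3,5-bis(methoxymethoxy)phenyl}-4-(phenylsulfonyl)pent-4-en-1-one | C=C(CCC(=O)c1cc(OCOC)c(Oc2cc(CCCCC/C=C/CCBr)cc(OCOC)c2)c(OCOC)c1)S(=O)(=O)c1ccccc1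
F0 | step 1 | none | none
F7 | step 8 | 7-{3-[4-(4-bromopent-4-enoyl)-2,6-bis(methoxymethoxy)phenoxy]-5-(methoxymethoxy)phenyl}-2-cyclopropylheptanoic acid (racemic) | OC(=O)C(CCCCCc1cc(OCOC)cc(Oc2c(OCOC)cc(cc2OCOC)C(=O)CCC(Br)=C)c1)C1CC1
F8 | step 8 | 7-{3-[2,6-bis(methoxymethoxy)-4-(4-(phenylsulfanyl)pent-4-enoyl)phenoxy]-5-(methoxymethoxy)phenyl}-2-cyclopropylheptanoic acid (racemic) | OC(=O)C(CCCCCc1cc(OCOC)cc(Oc2c(OCOC)cc(cc2OCOC)C(=O)CCC(=C)Sc3ccccc3)c1)C1CC1
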